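## Structural features

The target 12 is a monocyclic macrolactone: a 27-membered ring of 26 carbon atoms and one ring oxygen, with the ester joining the carbonyl carbon C1 to the oxygen on C26. Between these ends runs an unbranched chain of 25 methylene groups (C2 to C26) with no substituent, no unsaturation and no further heteroatom. There is no stereocentre, so no question of neighbouring stereocentres or relative configuration arises. The lactone is the only fragile group: hydroxide, alkoxides and strong nucleophiles can cleave it, hydride donors can reduce it, and strong base can deprotonate or halogenate C2. The real difficulty is twofold. A strain-free but entropically unfavourable 27-membered ring must be closed against oligomerisation, and a 26-carbon α,ω-difunctional chain cannot simply be bought, so one C–C bond has to be made in a stretch with no functional handle. The C11–C12 bond lies in this blank region and divides the chain into an 11-carbon acyl part (C1–C11) and a 15-carbon alkoxy part (C12–C26), both accessible as bifunctional chains. The key step exploits this bond: sulfur placed between C11 and C12 lets the ring be closed as a 28-membered thioether lactone, and its extrusion as SO2 from the derived sulfone joins C11 to C12 (10 + 15 methylenes plus the carbonyl carbon give exactly 26 carbons).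

## Logic of the disconnections

12 ⇒ 11. No bond is cut; a C11=C12 double bond is written into the chain of 12. An alkene at this position is what a sulfone extrusion delivers, so this brings out the retron of the key step. Nothing is gained in simplicity yet. The forward step must saturate the alkene of 11, whatever its geometry, without touching the lactone. That is a light demand, provided sulfur-containing residues from the preceding step are removed before the catalyst is added.

11 ⇒ 8 (key disconnection). The C11=C12 bond is cut and an SO2 group is inserted between the two carbons, turning the 27-membered ring of 11 into the 28-membered ring of 8. The cut is placed here because it splits the carbon chain into an 11-carbon and a 15-carbon arm that can each be sourced, and because sulfur offers a ring closure by alkylation of a soft nucleophile. The gain is that the only C–C bond to be made is no longer made in the ring-closing event. The forward step must halogenate alpha to the sulfonyl group, close a three-membered ring and lose SO2 in the presence of a lactone that can be saponified or enolised. Which alpha carbon is halogenated and which alkene geometry results do not matter.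

8 ⇒ 6. The two S=O bonds are removed. Only the sulfide oxidation level can be reached by a nucleophilic ring closure, so oxidation is placed after cyclisation. The forward step needs an electrophilic oxidant that passes cleanly through the sulfoxide to the sulfone and leaves the saturated ester alone.

6 ⇒ 5. One S–C bond is cut, the one on the alkoxy arm (ring positions 13 and 14 of 6), giving the open-chain 5 with thiol and bromide at its two ends. Thiolate alkylation is fast and irreversible, and a one-component closure needs only slow addition of a single substrate. Cutting both S–C bonds at once, with Na2S as the sulfur source, was set aside for two reasons. Na2S in protic or wet media is in effect hydrosulfide plus hydroxide or alkoxide and endangers the ester, and a two-component bridging adds a statistical element. The gain is an acyclic precursor that already contains the ester. The forward step demands high dilution, exclusion of oxygen, and a base that deprotonates the thiol without attacking the ester.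

5 ⇒ 3 + 4. The ester C(=O)–O bond is cut, giving a 15-carbon bromo alcohol 3 and an 11-carbon mercapto acid 4. This is the only heteroatom link between the arms, and 4 can be bought. The forward esterification must proceed with a free thiol and a primary bromide present, which points to acid catalysis with removal of water rather than an activated acyl donor.

3 ⇒ 2 ⇒ 1. The primary alcohol of 3 is traced back to the carboxylic acid of 2, and the C15–Br bond of 2 to the alkyl–oxygen bond of the lactone 1. The reason is supply: 1 is an inexpensive 15-carbon ring whose two ends are already differentiated. The forward steps demand cleavage of an unstrained lactone by bromide and a reduction of the acid that spares the C–Br bond.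

## Other disconnections considered

Alternative 1: The cut is the C1–C2 bond, made on a carbocyclic precursor that still lacks the ring oxygen.
- Forward: the diester A1 (dimethyl hexacosanedioate) would be reduced with sodium in hot toluene in the presence of chlorotrimethylsilane (acyloin condensation, Rühlmann variant). After hydrolytic work-up this gives the 26-membered acyloin A2 (racemic 2-hydroxycyclohexacosanone). Removal of the hydroxyl group (Zn, HCl, AcOH) would give the symmetrical ketone A3 (cyclohexacosanone), and Baeyer–Villiger oxidation would insert the ring oxygen to give 12.
- In favour: the closure occurs on the metal surface and tolerates large rings without extreme dilution, which makes it better than the chosen plan on the ring-closing event itself. The C–C bond and the ring are formed together, and the symmetry of A3 removes any regiochemical question in the oxygen insertion.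
- Against: A1 is not readily purchased, so the 26-carbon chain would need a C–C coupling sequence of its own, the very problem the chosen plan solves inside its key step. Three redox operations follow ring closure instead of one. Baeyer–Villiger oxidation of large unstrained ketones is expected to be slow and to need a strong peracid. Dispersed sodium with a chlorosilane is the more hazardous operation.
- Comparison: structurally both plans erase their auxiliary function completely (equal). Mechanistically an electron-transfer coupling stands against two polar steps, and the alternative never exposes a lactone to base, a point on which it is better. In step economy it is the weaker plan once the preparation of A1 is counted.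

Alternative 2: The cut is the C13–C14 bond, set in a 1,3-diyne so that both halves end in a terminal alkyne.
- Forward: the ester A6 (tridec-12-yn-1-yl tridec-12-ynoate) would be made from the acid A4 (tridec-12-ynoic acid) and the alcohol A5 (tridec-12-yn-1-ol), itself obtained from A4 by reduction. Eglinton coupling with Cu(OAc)2 in pyridine at high dilution would give the diyne lactone A7 (hexacosa-12,14-diyn-26-olide), and exhaustive hydrogenation over Pd/C would give 12.
- In favour: ring closure and C–C bond formation coincide and nothing has to be extruded. The coupling conditions should leave an ester untouched, which is better than the chosen plan on compatibility with the lactone. One building block serves both halves, and the finish is a single hydrogenation, equal to the chosen plan.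
- Against: A4 is not a commodity and would have to be made, for example by isomerising an internal alkyne to the chain terminus. The closure again needs high dilution, now with stoichiometric copper salt in large volumes of pyridine, and intermolecular coupling to acyclic or cyclic oligomers is the expected competitor.
- Comparison: structurally the rigid diyne rod fits easily into a 27-membered ring, so neither plan suffers from strain (equal). Mechanistically both depend on an intramolecular step outrunning its intermolecular counterpart; the thiolate alkylation is likely the faster closure, while the alkyne coupling builds the carbon skeleton directly. In step economy the alternative is shorter if A4 is at hand (reduction, esterification, coupling, hydrogenation) and longer if it is not.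

Alternative 3: The cuts are the C2=C3 and C10=C11 bonds of a dienoate, dividing the ring into an acrylate unit, an eight-carbon unit and a long alkenyl chain.
- Forward: A8 (cis-cyclooctene) and A9 (heptadec-16-en-1-yl acrylate) would be combined with the second-generation Grubbs catalyst RuCl2(=CHPh)(H2IMes)(PCy3) in dilute solution. The alkylidene formed at the terminal alkene of A9 opens A8, and the new alkylidene closes onto the acrylate. This gives A10 ((2E)-hexacosa-2,10-dien-26-olide, C10=C11 geometry mixed) and A11 (ethylene); hydrogenation of both double bonds would give 12.
- In favour: two C=C bonds and the ring arise in one operation from a cheap cyclic alkene under neutral conditions, and the conjugated double bond should form with E geometry. From the alkenol only three steps are needed (acylation, metathesis, hydrogenation), which is better step economy than the chosen plan. The final hydrogenation is its equal.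
- Against: the catalyst must engage three different alkenes in a fixed order. Ring-opening polymerisation of A8, multiple insertion of A8 (ring homologues larger by C8H14 that would be hard to separate from A10) and self-metathesis of A9 are all plausible. High dilution and tight control of stoichiometry would be needed. The 17-carbon alkenol required for A9 is not readily purchased, which erodes the advantage in step count.
- Comparison: structurally both plans use a transient handle that one hydrogenation erases (equal). Mechanistically the metathesis cascade is a reversible multicomponent process whose product distribution is hard to predict, whereas the chosen plan uses two irreversible, individually well-understood steps. The alternative is the more convergent and the gentler towards the ester; the chosen plan is the more predictable in what it delivers.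

Key step: step 6

Assumption: 11 is expected as an E/Z mixture and is named and drawn as the E isomer, since both isomers give 12 in step 7; 9 is drawn with bromine on the acyl-side alpha carbon, the other regioisomer being equivalent.

## Route

Step 1
Reactants: 1 15-pentadecanolide (oxacyclohexadecan-2-one)
Product: 2 15-bromopentadecanoic acid
Conditions: 48% aq. HBr, conc. H2SO4, AcOH, reflux
Reagents that add atoms: hydrogen bromide, Br
Why: Acid-mediated opening of the lactone with SN2 displacement by bromide at the primary C15–O carbon (directly on the protonated lactone or after acyl–oxygen cleavage, both paths converging under excess HBr); the chain is unchanged and the only product of the balanced reaction is the ω-bromo acid.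

Step 2
Reactants: 2 15-bromopentadecanoic acid
Product: 3 15-bromopentadecan-1-ol
Conditions: BH3·THF, THF, 0 °C → rt; then H2O
Reagents that add atoms: none
Why: Chemoselective borane reduction of a carboxylic acid to the primary alcohol; electrophilic BH3 neither reduces nor displaces a primary alkyl bromide, so the C–Br bond is carried through.

Step 3
Reactants: 3 15-bromopentadecan-1-ol; 4 11-sulfanylundecanoic acid (11-mercaptoundecanoic acid)
Product: 5 15-bromopentadecyl 11-sulfanylundecanoate
Conditions: TsOH·H2O (cat.), toluene, reflux, Dean–Stark, N2
Reagents that add atoms: none
Why: Fischer esterification driven by azeotropic removal of water; under acid catalysis the neutral thiol is a much poorer acyl acceptor than the alcohol (any thioester would revert to the more stable O-ester under the equilibrating conditions) and a poor nucleophile towards the primary bromide, and exclusion of air suppresses disulfide formation.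

Step 4
Reactants: 5 15-bromopentadecyl 11-sulfanylundecanoate
Product: 6 1-oxa-13-thiacyclooctacosan-2-one
Conditions: Cs2CO3, DMF (degassed), 55 °C, slow addition of 5 (syringe pump, final ca. 2 mM)
Reagents that add atoms: none
Why: Intramolecular SN2 thioetherification under high dilution (caesium-carbonate-mediated macrocyclisation of an ω-bromo thiol); the soft, weakly ion-paired thiolate alkylates the primary bromide quickly and irreversibly to close the 28-membered ring, while carbonate in dry DMF deprotonates the thiol but does not attack the ester.

Step 5
Reactants: 6 1-oxa-13-thiacyclooctacosan-2-one
Product: 8 1-oxa-13-thiacyclooctacosan-2-one 13,13-dioxide, via sulfoxide 7 (not isolated)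
Conditions: mCPBA (2.3 equiv), CH2Cl2, 0 °C → rt
Reagents that add atoms: 3-chloroperoxybenzoic acid (mCPBA), OOC(=O)c1cccc(Cl)c1
Why: Stepwise electrophilic S-oxidation of a dialkyl sulfide through the sulfoxide to the sulfone; a saturated lactone is inert to the peracid, and the stereogenic sulfur of 7 disappears on the second oxidation.

Step 6
Reactants: 8 1-oxa-13-thiacyclooctacosan-2-one 13,13-dioxide
Product: 11 (11E)-hexacos-11-en-26-olide, via bromo sulfone 9 (not isolated), via episulfone 10 (not isolated)
Conditions: C2Br2Cl4 (1.2 equiv), KOH/Al2O3, t-BuOH–THF, 0 °C → rt
Reagents that add atoms: none
Why: Ramberg–Bäcklund reaction with in situ halogenation, the closest known reaction type being the one-flask conversion of open-chain and macrocyclic dialkyl sulfones to alkenes with solid KOH/Al2O3 and a perhalogenated positive-halogen donor. Hydroxide removes a proton alpha to the sulfonyl group of 8 and the carbanion abstracts bromine from C2Br2Cl4, which collapses to tetrachloroethylene and bromide; bromination at either alpha carbon is acceptable because both lead to the same three-membered ring, and 9 carries the bromine only transiently. Deprotonation at the other alpha carbon and intramolecular 1,3-displacement of bromide close the thiirane 1,1-dioxide of 10 in a 3-exo-tet mode, and this is the event that forms the C11–C12 bond. Cheletropic loss of SO2, taken up by the excess base as sulfite, leaves the C11=C12 alkene, so the 27-membered ring of 11 arises by contraction of the 28-membered ring of 8 and not by a macrocyclisation. The stereocentres of 9 and 10 are transient and uncontrolled and 10 can epimerise under the basic conditions, so 11 is expected as a mixture rich in the E isomer; no stereocentre survives and the geometry is irrelevant to step 7. The selectivity required is reaction at the sulfone alpha carbons in preference to bromination alpha to the lactone carbonyl and to saponification; because the equilibrium acidities of the two kinds of C–H are close, this rests on the faster proton transfer from the four sulfone alpha C–H bonds, on the irreversible onward reaction of the brominated sulfone, on a near-stoichiometric charge of C2Br2Cl4, and on the low effective hydroxide concentration of supported KOH in t-BuOH–THF at 0 °C to rt. The carbonyl group lies ten carbons from sulfur and takes no part in the contraction.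

Step 7
Reactants: 11 (11E)-hexacos-11-en-26-olide
Product: 12 26-hexacosanolide (oxacycloheptacosan-2-one)
Conditions: H2 (1 atm), Pd/C (10%), EtOAc, rt
Reagents that add atoms: none
Why: Heterogeneous catalytic hydrogenation of an unhindered 1,2-disubstituted alkene; E and Z isomers converge on the same saturated lactone, nothing hydrogenolysable is present and no stereocentre is created.

## Compound list

1 | 15-pentadecanolide (oxacyclohexadecan-2-one), achiral | O=C1CCCCCCCCCCCCCCO1 | starting material
2 | 15-bromopentadecanoic acid, achiral | OC(=O)CCCCCCCCCCCCCCBr | intermediate
3 | 15-bromopentadecan-1-ol, achiral | OCCCCCCCCCCCCCCCBr | intermediate
4 | 11-sulfanylundecanoic acid (11-mercaptoundecanoic acid), achiral | OC(=O)CCCCCCCCCCS | starting material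
5 | 15-bromopentadecyl 11-sulfanylundecanoate, achiral | SCCCCCCCCCCC(=O)OCCCCCCCCCCCCCCCBr | intermediate
6 | 1-oxa-13-thiacyclooctacosan-2-one, achiral | O=C1CCCCCCCCCCSCCCCCCCCCCCCCCCO1 | intermediate
7 | 1-oxa-13-thiacyclooctacosan-2-one 13-oxide (sulfoxide, racemic at sulfur, not isolated) | O=C1CCCCCCCCCCS(=O)CCCCCCCCCCCCCCCO1 | intermediate
8 | 1-oxa-13-thiacyclooctacosan-2-one 13,13-dioxide, achiral | O=C1CCCCCCCCCCS(=O)(=O)CCCCCCCCCCCCCCCO1 | intermediate
9 | 12-bromo-1-oxa-13-thiacyclooctacosan-2-one 13,13-dioxide (racemic, not isolated; the 14-bromo regioisomer is equivalent) | O=C1CCCCCCCCCC(Br)S(=O)(=O)CCCCCCCCCCCCCCCO1 | intermediate
10 | trans-12-oxa-28-thiabicyclo[25.1.0]octacosan-11-one 28,28-dioxide (thiirane 1,1-dioxide fused across C11–C12 of the lactone, racemic, trans isomer drawn, not isolated) | O=C1CCCCCCCCC[C@@H]2[C@@H](CCCCCCCCCCCCCCO1)S2(=O)=O | intermediate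
11 | (11E)-hexacos-11-en-26-olide (E drawn; Z isomer expected alongside) | O=C1CCCCCCCCC/C=C/CCCCCCCCCCCCCCO1 | intermediate
12 | 26-hexacosanolide (oxacycloheptacosan-2-one), achiral | O=C1CCCCCCCCCCCCCCCCCCCCCCCCCO1 | target

## Step count and uncertain steps

Total step count: 7. Longest linear sequence: 7 steps (1 → 2 → 3 → 5 → 6 → 8 → 11 → 12); 4 enters at step 3.

Step 6 (key step). The most likely failures are hydroxide attack at the lactone carbonyl, bromine transfer to the lactone enolate, and a second bromination of the sulfone before ring closure. The lactone has to sit in a basic medium, the two kinds of alpha C–H differ little in acidity, and sulfones with two primary alpha carbons are prone to over-halogenation. The fallback separates halogenation from base treatment and sets out from 6. Chlorination alpha to sulfur with N-chlorosuccinimide in CH2Cl2 (by way of the chlorosulfonium ion) should give 12-chloro-1-oxa-13-thiacyclooctacosan-2-one F1; either alpha carbon may be chlorinated and both isomers converge. F1 is oxidised directly with mCPBA to 12-chloro-1-oxa-13-thiacyclooctacosan-2-one 13,13-dioxide F2. Treatment of F2 with KOt-Bu in THF at −78 °C → 0 °C is the classical Ramberg–Bäcklund reaction of a preformed α-halo sulfone. It uses a hindered, non-nucleophilic base with no hydroxide and no electrophilic halogen in the flask, and it returns to the route at 11.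

Step 4. Intermolecular thiolate alkylation could outrun ring closure and give oligomers, and oxidative coupling of the thiol to a disulfide could remove it before it alkylates. The cause would be too high a stationary concentration of 5 or traces of oxygen. The fallback moves the ring closure to the ester bond and sets out from 3 and 4. S-alkylation of the dianion of 4 with 3 (NaOH, aqueous EtOH, rt), an intermolecular reaction that needs no dilution, should give 11-[(15-hydroxypentadecyl)sulfanyl]undecanoic acid F3. Yamaguchi macrolactonisation of F3 (2,4,6-trichlorobenzoyl chloride, Et3N, THF; then DMAP, toluene, reflux, high dilution) returns to the route at 6.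

Step 3. Acylation or alkylation at sulfur could compete with O-acylation during the prolonged heating, and air oxidation of the thiol is possible. The fallback masks the thiol and sets out from 4. Trityl chloride in CH2Cl2 should give 11-(tritylsulfanyl)undecanoic acid F4. Steglich esterification with 3 (DCC, DMAP cat., CH2Cl2) gives 15-bromopentadecyl 11-(tritylsulfanyl)undecanoate F5. Detritylation with TFA and Et3SiH in CH2Cl2, conditions that leave the ester and the bromide alone, returns to the route at 5.

Step 1. Alkyl–oxygen cleavage of an unstrained lactone may stop short, leaving ω-hydroxy or ω-acetoxy acid that can re-esterify to oligomers, because this ring has no strain to drive the opening. The fallback reverses the order of reduction and bromination and sets out from 1. LiAlH4 in THF should give pentadecane-1,15-diol F6, and monobromination with 48% aq. HBr in refluxing toluene (two-phase, the monobromide being withdrawn into the organic layer) returns to the route at 3, bypassing 2.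

## Further compounds

F1 | step 6 | 12-chloro-1-oxa-13-thiacyclooctacosan-2-one (racemic; 14-chloro regioisomer equivalent) | O=C1CCCCCCCCCC(Cl)SCCCCCCCCCCCCCCCO1
F2 | step 6 | 12-chloro-1-oxa-13-thiacyclooctacosan-2-one 13,13-dioxide (racemic; 14-chloro regioisomer equivalent) | O=C1CCCCCCCCCC(Cl)S(=O)(=O)CCCCCCCCCCCCCCCO1
F3 | step 4 | 11-[(15-hydroxypentadecyl)sulfanyl]undecanoic acid | OC(=O)CCCCCCCCCCSCCCCCCCCCCCCCCCO
F4 | step 3 | 11-(tritylsulfanyl)undecanoic acid | OC(=O)CCCCCCCCCCSC(c1ccccc1)(c1ccccc1)c1ccccc1
F5 | step 3 | 15-bromopentadecyl 11-(tritylsulfanyl)undecanoate | BrCCCCCCCCCCCCCCCOC(=O)CCCCCCCCCCSC(c1ccccc1)(c1ccccc1)c1ccccc1
F6 | step 1 | pentadecane-1,15-diol | OCCCCCCCCCCCCCCCO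
A1 | alternative 1 | dimethyl hexacosanedioate | COC(=O)CCCCCCCCCCCCCCCCCCCCCCCCC(=O)OC
A2 | alternative 1 | 2-hydroxycyclohexacosanone (racemic) | O=C1CCCCCCCCCCCCCCCCCCCCCCCCC1O
A3 | alternative 1 | cyclohexacosanone | O=C1CCCCCCCCCCCCCCCCCCCCCCCCC1
A4 | alternative 2 | tridec-12-ynoic acid | OC(=O)CCCCCCCCCCC#C
A5 | alternative 2 | tridec-12-yn-1-ol | OCCCCCCCCCCCC#C
A6 | alternative 2 | tridec-12-yn-1-yl tridec-12-ynoate | C#CCCCCCCCCCCC(=O)OCCCCCCCCCCCC#C
A7 | alternative 2 | hexacosa-12,14-diyn-26-olide | O=C1CCCCCCCCCCC#CC#CCCCCCCCCCCCO1
A8 | alternative 3 | cis-cyclooctene | C1CC/C=C\CCC1
A9 | alternative 3 | heptadec-16-en-1-yl acrylate | C=CC(=O)OCCCCCCCCCCCCCCCC=C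
A10 | alternative 3 | (2E)-hexacosa-2,10-dien-26-olide (C10=C11 geometry mixed) | O=C1/C=C/CCCCCCC=CCCCCCCCCCCCCCCCO1
A11 | alternative 3 | ethylene | C=C
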